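**The task.** Two chain lengths are asked, and the third question follows from them, so one quantity has to serve both flasks, red and ochre.

| setting | theta | red | ochre |
|---|---|---|---|
| E | 0.075 M | 0.050 M | 0.050 M |
| J | 0.2 mol% | 0.2 mol% | 0.2 mol% |
| X | 57 µM | 57 µM | 15 µM |
| remark | run made earlier |  |  |
| time |  | 10 d | 10 d |

theta run (percent of the E charged)

| time / d | L / % | E / % |
|---|---|---|
| 0.208 | 6.3 | 92.8 |
| 0.500 | 55.3 | 44.6 |
| 1.04 | 70.1 | 30.2 |
| 1.67 | 69.9 | 30.2 |
| 2.00 | 70.4 | 30.4 |
| 3.00 | 70.1 | 30.1 |
| 4.00 | 70.2 | 30.0 |

(each reading ± 0.3 percentage points)

1. which of the two ends with the longer chains by the average number of monomer units in a chain (chains begun, living or dead) ("neither" if they lie within 10%) (red / ochre / neither)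
2. average number of monomer units in a chain (chains begun, living or dead) at the end, red
3. average number of monomer units in a chain (chains begun, living or dead) at the end, ochre

- the average divides the monomer in chains by the number of chains begun, living and dead together
- what may be going on: E + Q -> D + L; E + D -> L + D; L + D -> E + D; Q + X -> Z; J -> Q
- the earlier runs do not show the number of chains; that part of a forecast is a guess
- no earlier run changes the charge of J; that part of a forecast is a guess

**Monomer in chains.** The theta run levels off with E near 30.0% of 0.075 M, that is 0.0225 M. This is read as the equilibrium monomer concentration and assumed to hold in red and ochre, so each puts 0.0275 M into chains. Length is this amount divided by the number of chains, and the question becomes what happens to each Q released from J: it meets X and is lost to Z, or meets E and starts a chain.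

**Two extremes.** Suppose J is released in full within 10 d and X takes no Q. Chains then equal the J charged, 100 µM, and both flasks give 275. Suppose instead that X takes one Q per X before any chain starts. Chains then equal the surviving initiator, the J charged less the X charged: 43.0 µM in red, giving 640, and 85.0 µM in ochre, giving 324.

**Between them.** Red and ochre should each lie between their two extremes. Theta's slow start, 6.3% of L at 0.208 d and then 55.3% at 0.500 d, suggests that X intercepts Q first, so this reckoning commits to the second extreme. By the same subtraction theta has 93.0 µM of surviving initiator, and its readings are flat from 1.04 d. If the time constant scales inversely with chains, red needs about 2.25 d, which is shorter than the 10 d allowed.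

**The forecast.** The forecast names red, with 620 (440 to 800), lower than this reckoning, and 320 (270 to 380), on the ground: “I assume X removes Q nearly one-for-one”.

**The result.** The longer chains are in red: red ends at 637 with D at 4.30 × 10⁻⁵ M, and ochre at 322 with D at 8.50 × 10⁻⁵ M, against reckoned surviving initiator of 43.0 µM and 85.0 µM.

    E + Q → D + L (k = 0.00429 M⁻¹ s⁻¹)
    E + D → L + D, rate k2*[D]*[E] (k = 2.06 M⁻¹ s⁻¹)
    L + D → E + D, rate k3*[D] as long as [L] is above zero (k = 0.0466 s⁻¹)
    Q + X → Z (k = 122 M⁻¹ s⁻¹)
    J → Q (k = 3.18 × 10⁻⁵ s⁻¹)

The neighbouring flask is red with X raised to 9.7 × 10⁻⁵ M. Its surviving initiator is 3.00 µM, which gives a length of 9167. That flask gives 4930, with D at 5.56 × 10⁻⁶ M, Z at 9.44 × 10⁻⁵ M, less than the X charged, and 2.6% of its X still there at 10.0 d.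

(The earlier runs and the new flask stem from a simulated flask with made-up constants; the scatter is artificial.)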